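(The numbers in the tables are simulated for an exercise; scatter was added.)

I started from 1.51: the target of the red run over that of the amber run, both at 0.667 min.

| setting | amber | red | flask |
|---|---|---|---|
| starting material | 5 mM | 7.5 mM | 5.0 mM |
| reagent in the second phase | 2 equiv | 2 equiv | 2.00 equiv |
| remark | the very flask that is asked about, followed so far | run made earlier |  |
| time |  |  | 2.5 min |
| volume of the second phase over the first |  |  | 2.0 |

amber run (percent of the starting material charged)

| time / s | target / % | starting material / % |
|---|---|---|
| 20.0 | 6.7 | 95.5 |
| 40.0 | 9.6 | 89.1 |
| 60.0 | 16.3 | 85.6 |
| 80.0 | 17.7 | 81.5 |

red run (percent of the starting material charged)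

| time / min | target / % | starting material / % |
|---|---|---|
| 0.667 | 14.5 | 83.4 |
| 1.33 | 25.5 | 74.4 |
| 2.00 | 28.7 | 69.1 |
| 2.50 | 34.5 | 65.0 |

(scatter of a reading: 1 percentage point)

- in the second phase: reagent in the second phase; everything else is in the first
- charges count per volume of the first phase; a concentration in a rate is the amount of a species over the volume of its own phase; every rate counts per litre of the first phase
- the earlier runs hold the two phases in the same ratio of volumes as the flask asked about

- Friday's: doubling the transfer coefficient of the reagent in the second phase, all else as stated
- Wednesday's: doubling the amount of reagent in the second phase, all else as stated

1. amount of target at 2.5 min, in percent of the starting material charged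
2. the change that raises the amount of target at 2.5 min, in percent of the starting material charged most ("none" if none brings more than 2 percentage points) (Friday's / Wednesday's / none)
3. amount of target at 2.5 min, in percent of the starting material charged, after Wednesday's

1. I turned the question round: what would make Friday's pay? Transfer would have to be the rate-limiting step. Supply would then follow the reagent charge, which goes with the starting material at fixed equivalents. Both runs would gain the same fraction of their charge per minute, and the ratio would be 1.

2. The readings gave 1.51, beside a charge ratio of 1.50 and above 1. At 1.33 min the ratio was 1.44. With a scatter of 1 percentage point, I expected little from Friday's.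

3. So I scaled time by the charge. With the ratio of phase volumes held, I defined the matching time, a flask's time scaled by its reagent charge over the red run's reagent charge: 1.67 min for this flask.

4. Between the red readings around that time I read 27.1% of the charge as target. Wednesday's doubles the matching time to 3.34 min, past the last red reading of 34.5% at 2.50 min. I expected a gain beyond 7.4 points, over the margin of 2 points.

The forecast gave 28%, Wednesday's as the best change, and 43% after it, judging that “transfer does not look limiting”. Its first value lies above my 27.1%.

The flask gave 24.7%, and 39.9% after Wednesday's, so the forecast held. Wednesday's gained 15 points and Friday's 0.23 points.

    reagent in the reaction phase ⇌ reagent in the second phase, rate k1*([reagent in the reaction phase] - [reagent in the second phase]/K1) per volume of the first phase (partition coefficient = 4.38, kL = 0.376 s⁻¹)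
    starting material + reagent in the reaction phase ⇌ target (K = 550 L mol⁻¹, k = 3.63 L mol⁻¹ s⁻¹)
    reagent in the reaction phase + target → over-reacted product (k = 0.575 L mol⁻¹ s⁻¹)

Read at the flask's matching time of 1.67 min, the red readings stood 2.4 points above what the flask held at 2.5 min. The neighbour charged with 2.0 mM of starting material has a matching time of 0.667 min, where the red run read 14.5%, and that neighbour held 12.0% at 2.5 min.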